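**Retrosynthetic overview**

- The strategy rests on the single cyclohexene ring: C1 carries CO2Me and is joined to C2–H by the only ring alkene, C3 and C5 carry the two identical enoate esters, C4 carries the free OH (3,4-cis, 4,5-trans) and C6 is CH2.
- The C4 hydroxyl is traced back to a C4 formate and then to a C4 formyl group (Baeyer–Villiger, retention), so the oxygen between the two esters enters as carbon and no selective acylation of a triol is needed.
- The ring is cut at C3–C4 and C5–C6. The C1=C2 alkene is where a [4+2] retron requires it, giving the diene C6H2=C1(CO2Me)–C2H=C3H–O-acyl and the dienophile OHC–C4H=C5H–O-acyl (E).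
- Both addends are enol esters of (2E)-3-methylpent-2-enoic acid: the diene from the dienolate of methyl (2E)-2-methyl-4-oxobut-2-enoate, the dienophile from sodium malonaldehyde.
- Ring order: the one ring and all three stereocentres are formed together in step 7; steps 8 and 9 only exchange CHO for OH at C4.

Key step: step 7

Assumption: the open face of the bound dienophile is assigned from the formyl C–H···O binding model of 2-substituted acroleins, which calls for the (3aS) catalyst (SMILES Cc1ccccc1B1OC(c2ccccc2)(c2ccccc2)[C@@H]2CCCN12); if 12 binds in the alternative α-C–H···O mode, the (3aR) catalyst would be used instead with no other change.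

**Route**

Step 1
Reactants: 1 (2E)-3-methylpent-2-enoic acid
Product: 2 (2E)-3-methylpent-2-enoyl chloride
Conditions: (COCl)2 (1.2 equiv), N,N-dimethylformamide (cat.), CH2Cl2, 0 °C to rt; volatiles removed, used crude
Reagents that add atoms: oxalyl chloride, ClC(=O)C(=O)Cl
Why: Acid chloride formation through the chloroiminium (Vilsmeier-type) catalyst; no base is present, so neither vinylketene formation nor E/Z scrambling of the trisubstituted alkene is expected.

Step 2
Reactants: 3 2,2-dimethoxyacetaldehyde (60 wt % in water); 4 methyl 2-(triphenylphosphoranylidene)propanoate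
Product: 5 methyl (2E)-4,4-dimethoxy-2-methylbut-2-enoate
Conditions: CH2Cl2/H2O, rt, vigorous stirring
Reagents that add atoms: none
Why: Wittig olefination with an ester-stabilised ylide, which tolerates the aqueous aldehyde and should give the E trisubstituted alkene (ester trans to the acetal carbon) through the reversible, thermodynamically controlled oxaphosphetane.

Step 3
Reactants: 5 methyl (2E)-4,4-dimethoxy-2-methylbut-2-enoate
Product: 6 methyl (2E)-2-methyl-4-oxobut-2-enoate
Conditions: HCl (1 M aq., cat.), acetone/H2O, rt
Reagents that add atoms: water, O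
Why: Acid-catalysed acetal hydrolysis; the methyl ester is untouched under these mild conditions and the E alkene, the more stable isomer, should be retained.

Step 4
Reactants: 6 methyl (2E)-2-methyl-4-oxobut-2-enoate; 2 (2E)-3-methylpent-2-enoyl chloride
Product: 8 methyl (3E)-2-methylidene-4-{[(2E)-3-methylpent-2-enoyl]oxy}but-3-enoate, via potassium dienolate 7 (not isolated)
Conditions: KN(SiMe3)2 (1.05 equiv), THF, −78 °C, 6 added slowly to the base; then 2 (1.1 equiv), −78 to −40 °C; pH 7 buffer; stored cold with 2,6-di-tert-butyl-4-methylphenol and used promptly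
Reagents that add atoms: none
Why: Gamma-deprotonation of the enal at the C2 methyl group by the non-nucleophilic amide should give the cross-conjugated dienolate from the s-trans conformer, and the hard acid chloride acylates the potassium enolate on oxygen (enolate O-acylation) to fix the E enol ester.

Step 5
Reactants: 9 1,1,3,3-tetramethoxypropane
Product: 11 sodium (1E)-3-oxoprop-1-en-1-olate, via malonaldehyde 10 (not isolated)
Conditions: HCl (1 M aq., cat.), H2O, rt to 40 °C; then NaOH (1.0 equiv), 0 °C; concentrated, precipitated from acetone, dried in vacuo over P2O5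
Reagents that add atoms: water, O; sodium hydroxide, [Na+].[OH-]
Why: Double acetal hydrolysis followed by deprotonation of the acidic 1,3-dialdehyde, whose delocalised enolate should crystallise as the stable extended E salt.

Step 6
Reactants: 11 sodium (1E)-3-oxoprop-1-en-1-olate; 2 (2E)-3-methylpent-2-enoyl chloride
Product: 12 (1E)-3-oxoprop-1-en-1-yl (2E)-3-methylpent-2-enoate
Conditions: anhydrous MeCN, 0 °C to rt; filtered, concentrated, kept dry
Reagents that add atoms: none
Why: Enolate O-acylation of the malonaldehyde anion by the acid chloride, as known for aroyl chlorides; the extended form of the salt is acylated without C–C rotation, so the E vinylogous anhydride should result.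

Step 7
Reactants: 8 methyl (3E)-2-methylidene-4-{[(2E)-3-methylpent-2-enoyl]oxy}but-3-enoate; 12 (1E)-3-oxoprop-1-en-1-yl (2E)-3-methylpent-2-enoate
Product: 13 methyl (3R,4S,5R)-4-formyl-3,5-bis{[(2E)-3-methylpent-2-enoyl]oxy}cyclohex-1-ene-1-carboxylate
Conditions: (3aS)-1-(2-methylphenyl)-3,3-diphenyltetrahydro-1H,3H-pyrrolo[1,2-c][1,3,2]oxazaborole (20 mol %), HN(SO2CF3)2 (18 mol %), CH2Cl2, −78 °C; 12 (1 equiv), then 8 (2 equiv) added slowly, −78 to −40 °C; cold pH 7 buffer, short cold silica plug, used at once
Reagents that add atoms: none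
Why: Proposed new method: the N-protonated oxazaborolidine binds the formyl oxygen of 12 at boron (formyl C–H···O contact to the ring oxygen, s-trans enal lying over the cis phenyl group at C3 of the catalyst) and lowers the LUMO, so that diene 8 adds in a concerted but asynchronous normal-demand [4+2] cycloaddition in which bond C5–C6 runs ahead of bond C3–C4. The closest known reaction type is the oxazaborolidinium-catalysed enantioselective Diels–Alder reaction of enals with 1-acyloxy- and 1-silyloxybutadienes; a diene that also bears a 3-alkoxycarbonyl group and a 3-acyloxyacrolein as dienophile have not been shown in it, which is why the step is a proposal. The cyclohexene ring, the only ring of the target, closes in a suprafacial [4+2] mode from the diene carbons C6–C1–C2–C3 and the dienophile carbons C4–C5, leaving the C1=C2 alkene conjugated with the ester. C4 (S) is set by the catalyst, whose phenyl group covers one face of the bound enal so that the diene reaches the Re face of the formyl-bearing carbon; C5 (R) follows from C4 through the E geometry of 12, which places formyl and acyloxy trans on the new ring; C3 (R) follows from the E enol ester of 8 together with endo placement of the boron-bound formyl group (secondary overlap with C1–C2 of the diene), which places formyl and the C3 acyloxy group cis. Regioselectivity is needed and is secured twice over, since the 1-acyloxy and the 3-ester substituent of 8 both enlarge the HOMO coefficient at the CH2 terminus C6, which joins the carbon beta to the formyl group. Also needed are endo and facial selectivity, secured by the bound formyl group and the catalyst as described, and a rate advantage over self-dimerisation of 8, for which low temperature, excess 8 and its slow addition are used.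

Step 8
Reactants: 13 methyl (3R,4S,5R)-4-formyl-3,5-bis{[(2E)-3-methylpent-2-enoyl]oxy}cyclohex-1-ene-1-carboxylate
Product: 15 methyl (3R,4S,5R)-4-(formyloxy)-3,5-bis{[(2E)-3-methylpent-2-enoyl]oxy}cyclohex-1-ene-1-carboxylate, via peroxy hemiacetal 14 (not isolated)
Conditions: 3-chloroperoxybenzoic acid (1.5 equiv), Na2HPO4 (solid buffer), CH2Cl2, 0 °C to rt; aq. Na2S2O3, then aq. NaHCO3 wash
Reagents that add atoms: 3-chloroperoxybenzoic acid, OOC(=O)c1cccc(Cl)c1
Why: Baeyer–Villiger oxidation of an α-branched aldehyde: the peracid adds to the formyl group and the secondary carbon C4 should migrate to oxygen with retention, carrying the C4 configuration of step 7 into the formate, while the three ester-conjugated alkenes are epoxidised far more slowly.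

Step 9
Reactants: 15 methyl (3R,4S,5R)-4-(formyloxy)-3,5-bis{[(2E)-3-methylpent-2-enoyl]oxy}cyclohex-1-ene-1-carboxylate
Product: 16 methyl (3R,4S,5R)-4-hydroxy-3,5-bis{[(2E)-3-methylpent-2-enoyl]oxy}cyclohex-1-ene-1-carboxylate
Conditions: NaHCO3 (0.2 equiv), MeOH, 0 °C, short reaction time; pH 7 buffer
Reagents that add atoms: none
Why: Bicarbonate-catalysed methanolysis (transesterification): a formate is cleaved far faster than the conjugated β,β-disubstituted enoates or the methyl ester, so the C4 hydroxyl should be freed at 0 °C before acyl migration begins, and no stereocentre is touched.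

**Compound list**

1 | (2E)-3-methylpent-2-enoic acid | CC/C(C)=C/C(=O)O | starting material
2 | (2E)-3-methylpent-2-enoyl chloride | CC/C(C)=C/C(=O)Cl | intermediate
3 | 2,2-dimethoxyacetaldehyde | COC(OC)C=O | starting material
4 | methyl 2-(triphenylphosphoranylidene)propanoate | COC(=O)C(C)=P(c1ccccc1)(c1ccccc1)c1ccccc1 | starting material
5 | methyl (2E)-4,4-dimethoxy-2-methylbut-2-enoate | COC(OC)/C=C(\C)C(=O)OC | intermediate
6 | methyl (2E)-2-methyl-4-oxobut-2-enoate | O=C/C=C(\C)C(=O)OC | intermediate
7 | potassium (1E)-3-(methoxycarbonyl)buta-1,3-dien-1-olate | [K+].[O-]/C=C/C(=C)C(=O)OC | intermediate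
8 | methyl (3E)-2-methylidene-4-{[(2E)-3-methylpent-2-enoyl]oxy}but-3-enoate | C=C(C(=O)OC)/C=C/OC(=O)/C=C(\C)CC | intermediate
9 | 1,1,3,3-tetramethoxypropane | COC(CC(OC)OC)OC | starting material
10 | malonaldehyde (propanedial) | O=CCC=O | intermediate
11 | sodium (1E)-3-oxoprop-1-en-1-olate | [Na+].[O-]/C=C/C=O | intermediate
12 | (1E)-3-oxoprop-1-en-1-yl (2E)-3-methylpent-2-enoate | O=C/C=C/OC(=O)/C=C(\C)CC | intermediate
13 | methyl (3R,4S,5R)-4-formyl-3,5-bis{[(2E)-3-methylpent-2-enoyl]oxy}cyclohex-1-ene-1-carboxylate | CC/C(C)=C/C(=O)O[C@@H]1C=C(C(=O)OC)C[C@@H](OC(=O)/C=C(\C)CC)[C@@H]1C=O | intermediate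
14 | methyl (3R,4S,5R)-4-{[(3-chlorobenzoyl)peroxy](hydroxy)methyl}-3,5-bis{[(2E)-3-methylpent-2-enoyl]oxy}cyclohex-1-ene-1-carboxylate (carbinol centre undefined) | CC/C(C)=C/C(=O)O[C@@H]1C=C(C(=O)OC)C[C@@H](OC(=O)/C=C(\C)CC)[C@@H]1C(O)OOC(=O)c1cccc(Cl)c1 | intermediate
15 | methyl (3R,4S,5R)-4-(formyloxy)-3,5-bis{[(2E)-3-methylpent-2-enoyl]oxy}cyclohex-1-ene-1-carboxylate | CC/C(C)=C/C(=O)O[C@@H]1C=C(C(=O)OC)C[C@@H](OC(=O)/C=C(\C)CC)[C@@H]1OC=O | intermediate
16 | methyl (3R,4S,5R)-4-hydroxy-3,5-bis{[(2E)-3-methylpent-2-enoyl]oxy}cyclohex-1-ene-1-carboxylate (CNP0268575.1) | CC/C(C)=C/C(=O)O[C@@H]1C=C(C(=O)OC)C[C@@H](OC(=O)/C=C(\C)CC)[C@@H]1O | target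

**Step count**

Total: 9 steps. Longest linear sequence: 6 steps (steps 2, 3, 4, 7, 8, 9).

**Steps most likely to fail**

Step 7 (proposed new method). The electron-poor diene may react too slowly with the bound dienophile, so that its self-dimerisation takes over. The facial preference may be low or reversed if two binding modes compete, endo selectivity may erode, and the β-acyloxy aldehyde may lose carboxylate under the Lewis acid. The fallback uses known chemistry only and takes the ring from the chiral pool; it sets out from acid chloride 2 and returns to the route at target 16. Commercial methyl shikimate F1 would be silylated with tert-butyldimethylsilyl chloride and imidazole in N,N-dimethylformamide at the two flanking hydroxyls, the 4-hydroxyl between them being the least accessible, to give the 3,5-bis(tert-butyldimethylsilyl) ether F2. 4-Methoxybenzyl 2,2,2-trichloroacetimidate with catalytic CF3SO3H would then cap O4 as the 4-methoxybenzyl ether F3. HF·pyridine in THF would remove both silyl groups to give diol F4. Acylation with 2 in pyridine/CH2Cl2 at −20 to 0 °C would give the 3,5-diester F5. Finally 2,3-dichloro-5,6-dicyano-1,4-benzoquinone in wet CH2Cl2 would cleave the benzyl ether oxidatively to give 16.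

Step 8. Hydride instead of C4 may migrate in the peroxy hemiacetal, because C4 is flanked by two electron-withdrawing acyloxy carbons, and this would give the carboxylic acid; base-induced loss of carboxylate β to the formyl group is a second failure path. The fallback removes the competing hydride; it sets out from aldehyde 13 and returns at target 16. MeTi(OiPr)3 in THF at −40 °C, a weakly basic reagent that adds to aldehydes and not to esters, should give the carbinol F6 (methyl (3R,4S,5R)-4-(1-hydroxyethyl) diester). Dess–Martin periodinane in CH2Cl2 would oxidise it to the methyl ketone F7. Baeyer–Villiger oxidation with 3-chloroperoxybenzoic acid and NaHCO3 in CH2Cl2, where the secondary C4 competes only with methyl, should give the C4 acetate F8 with retention. Mg(OMe)2 in MeOH at 0 °C, which cleaves acetates in preference to conjugated hindered esters, would then free the hydroxyl to give 16.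

Step 4. The dienolate may condense with unreacted enal, be acylated on carbon, give the Z enol ester, or the product diene may polymerise during isolation. The fallback avoids a free dienolate; it sets out from enal 6 (with acid 1) and returns at diene 8. Soft enolisation of 6 with Me3SiOSO2CF3 and Et3N in Et2O at 0 °C should give the silyl dienol ether F9 (methyl (3E)-2-methylidene-4-[(trimethylsilyl)oxy]but-3-enoate). Acid 1 with cyanuric fluoride and pyridine in CH2Cl2 would give (2E)-3-methylpent-2-enoyl fluoride F10. F9 and F10 with catalytic [Bu4N][Ph3SiF2] in THF at −20 °C should undergo fluoride-catalysed exchange of silyl for acyl on oxygen with retention of the E geometry, giving 8.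

**Further compounds**

F1 | step 7 | methyl (3R,4S,5R)-3,4,5-trihydroxycyclohex-1-ene-1-carboxylate (methyl shikimate) | O[C@@H]1C=C(C(=O)OC)C[C@@H](O)[C@@H]1O
F2 | step 7 | methyl (3R,4S,5R)-3,5-bis[(tert-butyldimethylsilyl)oxy]-4-hydroxycyclohex-1-ene-1-carboxylate | CC(C)(C)[Si](C)(C)O[C@@H]1C=C(C(=O)OC)C[C@@H](O[Si](C)(C)C(C)(C)C)[C@@H]1O
F3 | step 7 | methyl (3R,4S,5R)-3,5-bis[(tert-butyldimethylsilyl)oxy]-4-[(4-methoxybenzyl)oxy]cyclohex-1-ene-1-carboxylate | CC(C)(C)[Si](C)(C)O[C@@H]1C=C(C(=O)OC)C[C@@H](O[Si](C)(C)C(C)(C)C)[C@@H]1OCc1ccc(OC)cc1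
F4 | step 7 | methyl (3R,4S,5R)-3,5-dihydroxy-4-[(4-methoxybenzyl)oxy]cyclohex-1-ene-1-carboxylate | O[C@@H]1C=C(C(=O)OC)C[C@@H](O)[C@@H]1OCc1ccc(OC)cc1
F5 | step 7 | methyl (3R,4S,5R)-4-[(4-methoxybenzyl)oxy]-3,5-bis{[(2E)-3-methylpent-2-enoyl]oxy}cyclohex-1-ene-1-carboxylate | CC/C(C)=C/C(=O)O[C@@H]1C=C(C(=O)OC)C[C@@H](OC(=O)/C=C(\C)CC)[C@@H]1OCc1ccc(OC)cc1
F6 | step 8 | methyl (3R,4S,5R)-4-(1-hydroxyethyl)-3,5-bis{[(2E)-3-methylpent-2-enoyl]oxy}cyclohex-1-ene-1-carboxylate (carbinol centre undefined) | CC/C(C)=C/C(=O)O[C@@H]1C=C(C(=O)OC)C[C@@H](OC(=O)/C=C(\C)CC)[C@@H]1C(C)O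
F7 | step 8 | methyl (3R,4S,5R)-4-acetyl-3,5-bis{[(2E)-3-methylpent-2-enoyl]oxy}cyclohex-1-ene-1-carboxylate | CC/C(C)=C/C(=O)O[C@@H]1C=C(C(=O)OC)C[C@@H](OC(=O)/C=C(\C)CC)[C@@H]1C(C)=O
F8 | step 8 | methyl (3R,4S,5R)-4-(acetyloxy)-3,5-bis{[(2E)-3-methylpent-2-enoyl]oxy}cyclohex-1-ene-1-carboxylate | CC/C(C)=C/C(=O)O[C@@H]1C=C(C(=O)OC)C[C@@H](OC(=O)/C=C(\C)CC)[C@@H]1OC(C)=O
F9 | step 4 | methyl (3E)-2-methylidene-4-[(trimethylsilyl)oxy]but-3-enoate | C=C(C(=O)OC)/C=C/O[Si](C)(C)C
F10 | step 4 | (2E)-3-methylpent-2-enoyl fluoride | CC/C(C)=C/C(=O)F
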